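The route rests on forming the spiro bond C5–C1 by contracting ring A of a decalin. The target's cyclopentane (C1–C5) carries the lactone oxygen on C3 and the side-chain carbon C11 on neighbouring C2, and shares C5 with the ring B cyclohexene whose C6 bears a methyl group; this array is the imprint of a photochemical dienone rearrangement. Irradiating a cross-conjugated hexalin dienone in aqueous acid joins C1 to C5, releases the angular carbon C10 from ring A as a carbinol and fixes C5 relative to the C6 methyl, all in one operation. The precursor is the (4aS,8S)-trans-4a,8-dimethyl dienone carrying CH2CO2Me on the α-carbon of its disubstituted enone arm.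

Key step: step 6

Atom labels (used for every spiro compound and for the descriptors in their names): the cyclopentane runs C5–C1–C2–C3–C4–C5, with the side chain on C2 (C11, carboxyl C12, methylene C13) and oxygen on C3; C5 is the spiro atom; ring B runs C5–C6–C7–C8–C9–C10, with methyl C15 on C6 and C14 on C10. Decalins carry naphthalene locants; C1, C2, C3, C4, C5, C6 and C10 correspond to C4, C3, C2, C1, C8a, C8 and C4a of the dienone.

Remark: the carbinol centre C10 of 12 is drawn for water entering anti to the breaking C1–C10 bond; it becomes trigonal in step 10, so the epimer would serve equally.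

Step 1
Reactants: 1 2,6-dimethylcyclohexanone (commercial cis/trans mixture); 2 (R)-1-phenylethylamine
Product: 3 N-[(1R)-1-phenylethyl]-2,6-dimethylcyclohexan-1-imine
Conditions: TsOH·H2O (cat.), toluene, reflux, Dean–Stark
Reagents that add atoms: none
Why: Acid-catalysed ketimine condensation driven by azeotropic removal of water should give the imine, the (R) amine being required because this auxiliary steers step 2 to the (S) quaternary centre that the target demands.

Step 2
Reactants: 3 imine; 4 methyl vinyl ketone
Product: 6 (2S)-2,6-dimethyl-2-(3-oxobutyl)cyclohexan-1-one (C6 epimers), via Michael adduct imine 5 (not isolated)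
Conditions: 4, THF, rt, 3 d; then 10% aq. AcOH, rt
Reagents that add atoms: water, O
Why: Asymmetric Michael addition of the secondary enamine tautomer of a chiral imine proceeds through a compact aza-ene-like transition state on the face away from the phenyl group, which for the (R) auxiliary gives the (S) quaternary centre (the (S) amine gives the (R) series), and mild acid hydrolysis then frees the ketone.

Step 3
Reactants: 6 diketone
Product: 7 (4aS,8S)-4a,8-dimethyl-4,4a,5,6,7,8-hexahydronaphthalen-2(3H)-one
Conditions: NaOMe, MeOH, reflux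
Reagents that add atoms: none
Why: Intramolecular aldol condensation (the ring-closing half of a Robinson annulation) should give the octalone, and under the equilibrating base the C8 methyl settles equatorial, trans to the angular methyl, by reversible γ-deprotonation.

Step 4
Reactants: 7 octalone; 8 methyl bromoacetate
Product: 9 methyl 2-[(4aS,8S)-4a,8-dimethyl-2-oxo-2,3,4,4a,5,6,7,8-octahydronaphthalen-3-yl]acetate (C3 epimers)
Conditions: LiN(iPr)2, THF, −78 °C; then 8, DMPU, −78 → −30 °C
Reagents that add atoms: none
Why: Kinetic deprotonation at the saturated α'-carbon gives the cross-conjugated dienolate, whose C-alkylation by the activated halide is a standard enolate alkylation, and the new centre becomes trigonal in step 5 so its configuration is immaterial.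

Step 5
Reactants: 9 alkylated octalone
Product: 10 methyl 2-[(4aS,8S)-4a,8-dimethyl-2-oxo-2,4a,5,6,7,8-hexahydronaphthalen-3-yl]acetate
Conditions: DDQ, dioxane, reflux
Reagents that add atoms: none
Why: DDQ dehydrogenation of a 4-en-3-one to the cross-conjugated dienone proceeds by hydride abstraction from the ring CH2 allylic to the kinetic dienol, the side-chain CH2 being deactivated by its ester, so the new double bond should be endocyclic.

Step 6
Reactants: 10 dienone ester
Product: 12 methyl 2-[(5R,6S,10S)-10-hydroxy-6,10-dimethyl-3-oxospiro[4.5]dec-1-en-2-yl]acetate, via bridged oxyallyl zwitterion 11 (not isolated)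
Conditions: hν (medium-pressure Hg lamp, Pyrex, λ > 300 nm), 45% aq. AcOH, N2, 20 °C
Reagents that add atoms: water, O
Why: Light absorption (n→π*) and intersystem crossing are followed by bonding between the two β-carbons C1 and C5 and electron demotion to the bridged oxyallyl zwitterion 11; in the acidic medium this is protonated on oxygen to a cyclopropylcarbinyl cation centred on C2, the outer cyclopropane bond C1–C10 breaks while water attacks C10 from the rear, and the enol left behind ketonises to the cyclopentenone. The closest known reaction type is the type A photorearrangement of cross-conjugated cyclohexadienones carried out in aqueous acetic acid, in which 2-alkyl dienones are diverted to spiro[4.5]decenones. The five-membered ring is closed by transannular 5-endo bonding of C1 to C5 across ring A (closure of the oxypentadienyl unit C1–C5, giving the bicyclo[3.1.0] array) and is completed when C10 leaves ring A, so the closure is a ring contraction. The spiro centre C5 is controlled by the angular centre C10, since C1 is tethered to C10 on the face of ring B opposite the angular methyl and stays there, which with the trans C6 methyl puts C1 and C15 on the same face as in the target; the carbinol C10 is set by backside entry of water and is erased in step 10. The step needs cleavage of C1–C10 in preference to C5–C10 (hydroazulenone) and to the 1,4-shift (lumiketone), and this is secured by the alkyl group on C2 against hydrogen on C4, which places the positive charge beside C1, together with the protic nucleophilic solvent that traps the zwitterion before it can shift.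

Step 7
Reactants: 12 spiro hydroxy enone
Product: 13 methyl 2-[(3R,5R,6S,10S)-3,10-dihydroxy-6,10-dimethylspiro[4.5]dec-1-en-2-yl]acetate
Conditions: (S)-2-methyl-CBS-oxazaborolidine (0.2 equiv), BH3·SMe2, THF, −20 °C; MeOH quench, neutral work-up
Reagents that add atoms: none
Why: Corey–Bakshi–Shibata reduction is 1,2-selective for enones and treats the substituted alkene arm C2 as the large group, so the (S) catalyst should deliver hydride to the C3 face turned toward C6 and place the hydroxyl on the side of C10, a sense the substrate reinforces because that face is flanked by the tertiary C6 and not by the fully substituted C10.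

Step 8
Reactants: 13 allylic alcohol
Product: 14 methyl 2-[(3R,5R,6S,10S)-3-(tert-butyldimethylsilyloxy)-10-hydroxy-6,10-dimethylspiro[4.5]dec-1-en-2-yl]acetate
Conditions: TBSCl, imidazole, DMF, rt
Reagents that add atoms: tert-butyldimethylsilyl chloride, CC(C)(C)[Si](C)(C)Cl
Why: Imidazole-mediated silyl ether formation takes the secondary allylic hydroxyl and leaves the hindered tertiary carbinol free, and the ether both keeps the hydroxy ester from lactonising (so that no acidic lactone is present during the later ketone enolate chemistry) and supplies the bulk that directs step 9.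

Step 9
Reactants: 14 silyl ether
Product: 15 methyl 2-[(2R,3R,5R,6S,10S)-3-(tert-butyldimethylsilyloxy)-10-hydroxy-6,10-dimethylspiro[4.5]decan-2-yl]acetate
Conditions: H2 (3 atm), 5% Rh on Al2O3, EtOAc, rt
Reagents that add atoms: none
Why: Heterogeneous catalytic hydrogenation should add both hydrogens to the cyclopentene face opposite the adjacent bulky silyloxy group, so C2 receives hydrogen anti to the C3 oxygen and its acetate arm ends cis to that oxygen, rhodium being chosen over palladium to avoid allylic C–O hydrogenolysis.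

Step 10
Reactants: 15 tertiary carbinol
Product: 16 methyl 2-[(2R,3R,5R,6S)-3-(tert-butyldimethylsilyloxy)-6,10-dimethylspiro[4.5]dec-9-en-2-yl]acetate
Conditions: SOCl2, pyridine, CH2Cl2, −20 → 0 °C
Reagents that add atoms: none
Why: Dehydration through the chlorosulfite is an E2 elimination in which the axial C10 oxygen and the axial hydrogen on C9 are antiperiplanar, which should give the trisubstituted ring alkene, while the basic medium avoids a free C10 cation that could trigger a 1,2-shift of a spiro bond.

Step 11
Reactants: 16 ring alkene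
Product: 17 methyl 2-[(2R,3R,5R,6S)-3-(tert-butyldimethylsilyloxy)-6,10-dimethyl-8-oxospiro[4.5]dec-9-en-2-yl]acetate
Conditions: CrO3, 3,5-dimethylpyrazole, CH2Cl2, −20 °C
Reagents that add atoms: chromium trioxide, O=[Cr](=O)=O
Why: Allylic oxidation with the CrO3–dimethylpyrazole complex should convert the ring CH2 next to the less substituted alkene carbon into the enone carbonyl, since the other ring allylic position is the quaternary C5 and the C14 methyl reacts more slowly.

Step 12
Reactants: 17 enone
Product: 18 methyl 2-[(2R,3R,5R,6R,7S)-3-(tert-butyldimethylsilyloxy)-7-hydroxy-6,10-dimethyl-8-oxospiro[4.5]dec-9-en-2-yl]acetate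
Conditions: NaN(SiMe3)2, THF, −78 °C; then 2-(phenylsulfonyl)-3-phenyloxaziridine, −78 °C; aq. NH4Cl
Reagents that add atoms: 2-(phenylsulfonyl)-3-phenyloxaziridine (Davis reagent), O=S(=O)(c1ccccc1)N1OC1c1ccccc1
Why: Davis oxidation of the kinetic α'-enolate (the ketone is deprotonated ahead of the less acidic ester) should deliver oxygen to C7 on the face away from the neighbouring C6 methyl, giving the trans hydroxy ketone, which is also the more stable epimer.

Step 13
Reactants: 18 hydroxy enone
Product: 19 methyl 2-[(2R,3R,5R,6R,7S,8S)-3-(tert-butyldimethylsilyloxy)-7,8-dihydroxy-6,10-dimethylspiro[4.5]dec-9-en-2-yl]acetate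
Conditions: NaBH4, CeCl3·7H2O, MeOH, −78 °C
Reagents that add atoms: none
Why: Luche reduction is 1,2-selective and adds hydride along the axial trajectory of the cyclohexenone, so the new C8 hydroxyl should be pseudo-equatorial and trans to the equatorial C7 hydroxyl.

Step 14
Reactants: 19 silyl ether diol
Product: 21 (2R,3R,5R,6R,7S,8S)-7,8-dihydroxy-6,10-dimethylspiro[4.5]dec-9-ene-2-acetic acid 3-lactone (cis-fused γ-lactone through O3), via triol methyl ester 20 (not isolated)
Conditions: Bu4NF, THF, 0 °C → rt; aq. NH4Cl
Reagents that add atoms: none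
Why: Fluoride desilylation frees the C3 alkoxide, which sits cis to the acetate arm and should close the γ-lactone by intramolecular transesterification, the cis ring fusion being the only unstrained one.

Step 15
Reactants: 21 diol lactone
Product: 22 7,8-bis(triethylsilyl) ether of 21
Conditions: TESOTf, 2,6-lutidine, CH2Cl2, −78 → 0 °C
Reagents that add atoms: triethylsilyl trifluoromethanesulfonate, CC[Si](CC)(CC)OS(=O)(=O)C(F)(F)F
Why: Silyl triflate silylation protects both secondary hydroxyls so that the lactone α-CH2 is the only acidic site in the next step.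

Step 16
Reactants: 22 protected lactone; 23 dimethylmethylideneammonium iodide (Eschenmoser's salt)
Product: 26 2-[(2R,3R,5R,6R,7S,8S)-3-hydroxy-6,10-dimethyl-7,8-bis(triethylsilyloxy)spiro[4.5]dec-9-en-2-yl]prop-2-enoic acid γ-lactone, via Mannich base 24 (not isolated), via methiodide 25 (not isolated)
Conditions: LiN(iPr)2, THF, −78 °C; 23, −78 °C → rt; then MeI, THF, rt; then aq. NaHCO3, EtOAc, rt
Reagents that add atoms: none
Why: Mannich aminomethylation of the lactone enolate followed by N-quaternisation and base-induced β-elimination of the amine is the standard α-methylenation of γ-lactones and creates no stereocentre.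

Step 17
Reactants: 26 α-methylene lactone
Product: 27 2-[(2R,3R,5R,6R,7S,8S)-3-hydroxy-10-(hydroxymethyl)-6-methyl-7,8-bis(triethylsilyloxy)spiro[4.5]dec-9-en-2-yl]prop-2-enoic acid γ-lactone
Conditions: SeO2 (0.5 equiv), tBuOOH, CH2Cl2, rt
Reagents that add atoms: tert-butyl hydroperoxide (oxygen donor through catalytic SeO2), CC(C)(C)OO
Why: Selenium dioxide allylic hydroxylation (ene reaction then 2,3-sigmatropic shift) attacks α to the more substituted alkene carbon, and since the only such position with hydrogen is the C14 methyl (the other is quaternary C5) it should give the primary allylic alcohol, the electron-poor lactone methylene being inert.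

Step 18
Reactants: 27 allylic alcohol; 28 angelic acid
Product: 29 7,8-bis(triethylsilyl) ether of the target (C14 angelate)
Conditions: 28, 2,4,6-trichlorobenzoyl chloride, Et3N, toluene, rt; then 27, 60 °C
Reagents that add atoms: none
Why: Yamaguchi esterification through the mixed anhydride, run without a nucleophilic catalyst, should acylate the primary allylic alcohol while keeping the (Z) double bond of the angelate from isomerising to the tiglate.

Step 19
Reactants: 29 protected target
Product: 30 target CNP0224912.1
Conditions: HF·pyridine, pyridine, THF, 0 °C → rt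
Reagents that add atoms: none
Why: Fluoride-mediated silyl ether cleavage under buffered, weakly acidic conditions should remove both triethylsilyl groups and leave the angelate, the allylic system and the α-methylene lactone untouched.

Compound list

1 | 2,6-dimethylcyclohexanone (cis/trans mixture) | CC1CCCC(C)C1=O | starting material
2 | (R)-1-phenylethylamine | C[C@@H](N)c1ccccc1 | starting material
3 | N-[(1R)-1-phenylethyl]-2,6-dimethylcyclohexan-1-imine | CC1CCCC(C)C1=N[C@H](C)c1ccccc1 | intermediate
4 | methyl vinyl ketone | CC(=O)C=C | starting material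
5 | (2S)-2,6-dimethyl-2-(3-oxobutyl)-N-[(1R)-1-phenylethyl]cyclohexan-1-imine (formed in the flask) | CC(=O)CC[C@]1(C)CCCC(C)C1=N[C@H](C)c1ccccc1 | intermediate
6 | (2S)-2,6-dimethyl-2-(3-oxobutyl)cyclohexan-1-one (C6 epimers) | CC(=O)CC[C@]1(C)CCCC(C)C1=O | intermediate
7 | (4aS,8S)-4a,8-dimethyl-4,4a,5,6,7,8-hexahydronaphthalen-2(3H)-one | O=C1CC[C@]2(C)CCC[C@H](C)C2=C1 | intermediate
8 | methyl bromoacetate | COC(=O)CBr | starting material
9 | methyl 2-[(4aS,8S)-4a,8-dimethyl-2-oxo-2,3,4,4a,5,6,7,8-octahydronaphthalen-3-yl]acetate (C3 epimers) | COC(=O)CC1C[C@]2(C)CCC[C@H](C)C2=CC1=O | intermediate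
10 | methyl 2-[(4aS,8S)-4a,8-dimethyl-2-oxo-2,4a,5,6,7,8-hexahydronaphthalen-3-yl]acetate | COC(=O)CC1=C[C@]2(C)CCC[C@H](C)C2=CC1=O | intermediate
11 | C1–C5 bonded cyclopropane-bridged oxyallyl zwitterion (formed in the flask) | COC(=O)C[C+]1C([O-])=C[C@]23[C@@H](C)CCC[C@@]2(C)[C@H]13 | intermediate
12 | methyl 2-[(5R,6S,10S)-10-hydroxy-6,10-dimethyl-3-oxospiro[4.5]dec-1-en-2-yl]acetate | COC(=O)CC1=C[C@]2(CC1=O)[C@@](C)(O)CCC[C@@H]2C | intermediate
13 | methyl 2-[(3R,5R,6S,10S)-3,10-dihydroxy-6,10-dimethylspiro[4.5]dec-1-en-2-yl]acetate | COC(=O)CC1=C[C@]2(C[C@H]1O)[C@@](C)(O)CCC[C@@H]2C | intermediate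
14 | methyl 2-[(3R,5R,6S,10S)-3-(tert-butyldimethylsilyloxy)-10-hydroxy-6,10-dimethylspiro[4.5]dec-1-en-2-yl]acetate | COC(=O)CC1=C[C@]2(C[C@H]1O[Si](C)(C)C(C)(C)C)[C@@](C)(O)CCC[C@@H]2C | intermediate
15 | methyl 2-[(2R,3R,5R,6S,10S)-3-(tert-butyldimethylsilyloxy)-10-hydroxy-6,10-dimethylspiro[4.5]decan-2-yl]acetate | COC(=O)C[C@H]1C[C@]2(C[C@H]1O[Si](C)(C)C(C)(C)C)[C@@](C)(O)CCC[C@@H]2C | intermediate
16 | methyl 2-[(2R,3R,5R,6S)-3-(tert-butyldimethylsilyloxy)-6,10-dimethylspiro[4.5]dec-9-en-2-yl]acetate | COC(=O)C[C@H]1C[C@]2(C[C@H]1O[Si](C)(C)C(C)(C)C)C(C)=CCC[C@@H]2C | intermediate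
17 | methyl 2-[(2R,3R,5R,6S)-3-(tert-butyldimethylsilyloxy)-6,10-dimethyl-8-oxospiro[4.5]dec-9-en-2-yl]acetate | COC(=O)C[C@H]1C[C@]2(C[C@H]1O[Si](C)(C)C(C)(C)C)C(C)=CC(=O)C[C@@H]2C | intermediate
18 | methyl 2-[(2R,3R,5R,6R,7S)-3-(tert-butyldimethylsilyloxy)-7-hydroxy-6,10-dimethyl-8-oxospiro[4.5]dec-9-en-2-yl]acetate | COC(=O)C[C@H]1C[C@]2(C[C@H]1O[Si](C)(C)C(C)(C)C)C(C)=CC(=O)[C@@H](O)[C@@H]2C | intermediate
19 | methyl 2-[(2R,3R,5R,6R,7S,8S)-3-(tert-butyldimethylsilyloxy)-7,8-dihydroxy-6,10-dimethylspiro[4.5]dec-9-en-2-yl]acetate | COC(=O)C[C@H]1C[C@]2(C[C@H]1O[Si](C)(C)C(C)(C)C)C(C)=C[C@H](O)[C@@H](O)[C@@H]2C | intermediate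
20 | methyl 2-[(2R,3R,5R,6R,7S,8S)-3,7,8-trihydroxy-6,10-dimethylspiro[4.5]dec-9-en-2-yl]acetate (formed in the flask) | COC(=O)C[C@H]1C[C@]2(C[C@H]1O)C(C)=C[C@H](O)[C@@H](O)[C@@H]2C | intermediate
21 | (2R,3R,5R,6R,7S,8S)-7,8-dihydroxy-6,10-dimethylspiro[4.5]dec-9-ene-2-acetic acid 3-lactone | O=C1O[C@@H]2C[C@@]3(C[C@@H]2C1)C(C)=C[C@H](O)[C@@H](O)[C@@H]3C | intermediate
22 | 7,8-bis(triethylsilyl) ether of 21 | O=C1O[C@@H]2C[C@@]3(C[C@@H]2C1)C(C)=C[C@H](O[Si](CC)(CC)CC)[C@@H](O[Si](CC)(CC)CC)[C@@H]3C | intermediate
23 | dimethylmethylideneammonium iodide (Eschenmoser's salt) | C=[N+](C)C.[I-] | starting material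
24 | 11-(dimethylaminomethyl) derivative of 22 (C11 epimers; formed in the flask) | O=C1O[C@@H]2C[C@@]3(C[C@@H]2C1CN(C)C)C(C)=C[C@H](O[Si](CC)(CC)CC)[C@@H](O[Si](CC)(CC)CC)[C@@H]3C | intermediate
25 | trimethylammonium iodide of 24 (formed in the flask) | O=C1O[C@@H]2C[C@@]3(C[C@@H]2C1C[N+](C)(C)C)C(C)=C[C@H](O[Si](CC)(CC)CC)[C@@H](O[Si](CC)(CC)CC)[C@@H]3C.[I-] | intermediate
26 | 2-[(2R,3R,5R,6R,7S,8S)-3-hydroxy-6,10-dimethyl-7,8-bis(triethylsilyloxy)spiro[4.5]dec-9-en-2-yl]prop-2-enoic acid γ-lactone | C=C1C(=O)O[C@@H]2C[C@@]3(C[C@H]12)C(C)=C[C@H](O[Si](CC)(CC)CC)[C@@H](O[Si](CC)(CC)CC)[C@@H]3C | intermediate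
27 | 2-[(2R,3R,5R,6R,7S,8S)-3-hydroxy-10-(hydroxymethyl)-6-methyl-7,8-bis(triethylsilyloxy)spiro[4.5]dec-9-en-2-yl]prop-2-enoic acid γ-lactone | C=C1C(=O)O[C@@H]2C[C@@]3(C[C@H]12)C(CO)=C[C@H](O[Si](CC)(CC)CC)[C@@H](O[Si](CC)(CC)CC)[C@@H]3C | intermediate
28 | angelic acid, (Z)-2-methylbut-2-enoic acid | C/C=C(/C)C(=O)O | starting material
29 | 7,8-bis(triethylsilyl) ether of the target | C=C1C(=O)O[C@@H]2C[C@@]3(C[C@H]12)C(COC(=O)/C(C)=C\C)=C[C@H](O[Si](CC)(CC)CC)[C@@H](O[Si](CC)(CC)CC)[C@@H]3C | intermediate
30 | CNP0224912.1: 2-[(2R,3R,5R,6R,7S,8S)-10-[(angeloyloxy)methyl]-3,7,8-trihydroxy-6-methylspiro[4.5]dec-9-en-2-yl]prop-2-enoic acid γ-lactone (through O3) | C=C1C(=O)O[C@@H]2C[C@@]3(C[C@H]12)C(COC(=O)/C(C)=C\C)=C[C@H](O)[C@@H](O)[C@@H]3C | target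

Total step count: 19. Longest linear sequence: 19 steps (1 to 30; all other inputs are commercial).

Steps most likely to fail

1. Step 6. The zwitterion may partition away from the spiro channel: cleavage of the inner bond C5–C10 (hydroazulenone) or a 1,4-shift (lumiketone) can compete because the ester-bearing arm on C2 is a weaker donor than a plain alkyl group, and the cyclopentenone product can be photolysed further. The fallback sets out from 7 and returns at 12. Alkylation of the kinetic enolate of 7 with allyl bromide (LiN(iPr)2, THF, −78 °C) should give (4aS,8S)-3-allyl-4a,8-dimethyl-4,4a,5,6,7,8-hexahydronaphthalen-2(3H)-one F1. DDQ in refluxing dioxane should give the 3-allyl dienone F2, whose substituent is a plain alkyl donor of the kind for which spiro formation is the established course. The same irradiation should give the allyl spiro hydroxy enone F3. Lemieux–Johnson cleavage of the terminal alkene (OsO4 cat., NaIO4, 2,6-lutidine, dioxane/water) should give the aldehyde F4, Pinnick oxidation (NaClO2, NaH2PO4, 2-methyl-2-butene, tBuOH/water) the acid F5, and Me3SiCHN2 in MeOH/toluene should return 12.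

2. Step 11. Hydrogen abstraction can wander to the C14 methyl, or the oxidation can stall or over-oxidise, eroding the yield of enone. The fallback sets out from 16 and returns at 17. Epoxidation (mCPBA, NaHCO3, CH2Cl2) should give the 9,10-epoxide F6. PhSeNa (from PhSeSePh and NaBH4, EtOH) should open it at the less hindered C9 to the hydroxy selenide F7. H2O2/pyridine oxidises selenium, and the selenoxide can eliminate only toward C8, giving the tertiary allylic alcohol F8. Pyridinium chlorochromate, (C5H5NH)[CrO3Cl], should then effect the Babler–Dauben oxidative 1,3-transposition to 17.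

3. Step 10. Elimination can run toward the methyl group instead of into the ring, above all if part of the carbinol carries its oxygen equatorial and so has no antiperiplanar ring hydrogen. The fallback sets out from 15 and returns at 16: the dehydration is run without regard to regiochemistry and the exocyclic alkene F9 is moved into the ring with RhCl3·3H2O in EtOH at 70 °C (rhodium hydride addition and elimination), the trisubstituted ring alkene 16 being the thermodynamic isomer.

Further compounds

F1 | step 6 | (4aS,8S)-3-allyl-4a,8-dimethyl-4,4a,5,6,7,8-hexahydronaphthalen-2(3H)-one (C3 epimers) | C=CCC1C[C@]2(C)CCC[C@H](C)C2=CC1=O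
F2 | step 6 | (4aS,8S)-3-allyl-4a,8-dimethyl-5,6,7,8-tetrahydronaphthalen-2(4aH)-one | C=CCC1=C[C@]2(C)CCC[C@H](C)C2=CC1=O
F3 | step 6 | (5R,6S,10S)-10-hydroxy-6,10-dimethyl-2-(prop-2-enyl)spiro[4.5]dec-1-en-3-one | C=CCC1=C[C@]2(CC1=O)[C@@](C)(O)CCC[C@@H]2C
F4 | step 6 | 2-[(5R,6S,10S)-10-hydroxy-6,10-dimethyl-3-oxospiro[4.5]dec-1-en-2-yl]acetaldehyde | O=CCC1=C[C@]2(CC1=O)[C@@](C)(O)CCC[C@@H]2C
F5 | step 6 | 2-[(5R,6S,10S)-10-hydroxy-6,10-dimethyl-3-oxospiro[4.5]dec-1-en-2-yl]acetic acid | OC(=O)CC1=C[C@]2(CC1=O)[C@@](C)(O)CCC[C@@H]2C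
F6 | step 11 | 9,10-epoxide of 16 (either face) | COC(=O)C[C@H]1C[C@]2(C[C@H]1O[Si](C)(C)C(C)(C)C)C3(C)OC3CC[C@@H]2C
F7 | step 11 | methyl 2-[(2R,3R,5R,6S)-3-(tert-butyldimethylsilyloxy)-10-hydroxy-6,10-dimethyl-9-(phenylselanyl)spiro[4.5]decan-2-yl]acetate | COC(=O)C[C@H]1C[C@]2(C[C@H]1O[Si](C)(C)C(C)(C)C)C(C)(O)C([Se]c3ccccc3)CC[C@@H]2C
F8 | step 11 | methyl 2-[(2R,3R,5R,6S)-3-(tert-butyldimethylsilyloxy)-10-hydroxy-6,10-dimethylspiro[4.5]dec-8-en-2-yl]acetate | COC(=O)C[C@H]1C[C@]2(C[C@H]1O[Si](C)(C)C(C)(C)C)C(C)(O)C=CC[C@@H]2C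
F9 | step 10 | methyl 2-[(2R,3R,5R,6S)-3-(tert-butyldimethylsilyloxy)-6-methyl-10-methylidenespiro[4.5]decan-2-yl]acetate | COC(=O)C[C@H]1C[C@]2(C[C@H]1O[Si](C)(C)C(C)(C)C)C(=C)CCC[C@@H]2C
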